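## Retrosynthetic overview

1. Target 42 ⇐ deprotection of ketone 40 ⇐ ring A aryllithium 38 (from bromide 37) + oxane aldehyde 22, then oxidation.
2. Oxane 22 ⇐ ring closed last by intramolecular SN2 (C2 alkoxide onto a C6 mesylate, inversion) ⇐ open-chain Weinreb amide 18 ⇐ δ-lactone 16.
3. Lactone 16 ⇐ key intermolecular aldol of lactone enolate 13 with aldehyde 5 (C2–C3 bond), then oxidation and chelate-controlled reduction; lactone 12 ⇐ cuprate 1,4-addition to dihydropyranone 9 ⇐ Keck allylation of aldehyde 3, acrylate, ring-closing metathesis.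
4. Bromide 37 ⇐ anti-SN2′ coupling of metalated ring A (from 32) with allylic picolinate 30 ⇐ Keck allylation of 3, oxidative cleavage, Nozaki–Hiyama–Kishi alkenylation, CBS reduction.
5. Ring order: δ-lactone template (step 7) → opened (step 13) → oxane (step 16); all benzene rings are purchased.

Assumption: the target is taken exactly as drawn in the SMILES: oxane (2R,3R,4S,6S) (2-aryl/3-acyl trans, 3-acyl/4-styryl cis, 4-styryl/6-arylethyl cis, 2-aryl/6-arylethyl trans), R at the diarylmethine carbon, S at the carbinol.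

Abbreviations: Ar = 4-(triisopropylsilyloxy)phenyl; TIPS = Si(i-Pr)3; TBS = SiMe2(t-Bu); TES = SiEt3; MOM = CH2OMe. Oxane/lactone locants C2–C6 are those of the final oxane ring.

## Route

**Step 1**
Reactants: 1 methyl 3-(4-hydroxyphenyl)propanoate
Product: 2 methyl 3-Ar-propanoate
Conditions: i-Pr3SiCl, imidazole, DMF, rt
Reagents that add atoms: chlorotriisopropylsilane, CC(C)[Si](Cl)(C(C)C)C(C)C
Why: Phenol silylation (silyl ether formation) gives a bulky aryl TIPS ether that tolerates all later organometallic and basic steps.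

**Step 2**
Reactants: 2 methyl 3-Ar-propanoate
Product: 3 3-Ar-propanal
Conditions: i-Bu2AlH (1.05 equiv), CH2Cl2, −78 °C; aq. KNaC4H4O6
Reagents that add atoms: none
Why: Partial ester reduction stops at the aldehyde because the aluminium hemiacetal is stable at −78 °C and collapses only on work-up.

**Step 3**
Reactants: 4 4-hydroxybenzaldehyde
Product: 5 4-(triisopropylsilyloxy)benzaldehyde
Conditions: i-Pr3SiCl, imidazole, DMF, rt
Reagents that add atoms: chlorotriisopropylsilane, CC(C)[Si](Cl)(C(C)C)C(C)C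
Why: Phenol silylation as in step 1; aldehyde 5 serves both the Takai step and the key aldol.

**Step 4**
Reactants: 5 4-(triisopropylsilyloxy)benzaldehyde
Product: 6 (E)-1-(2-iodoethenyl)-4-(triisopropylsilyloxy)benzene
Conditions: CrCl2 (6 equiv), CHI3 (2 equiv), THF–dioxane, 0 °C → rt
Reagents that add atoms: iodoform, IC(I)I
Why: Takai olefination; the gem-dichromium carbenoid adds to the aldehyde and eliminates to the E-vinyl iodide with high selectivity for aromatic aldehydes.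

**Step 5**
Reactants: 3 3-Ar-propanal
Product: 7 (R)-1-Ar-hex-5-en-3-ol
Conditions: (S)-BINOL (10 mol%), Ti(OiPr)4 (10 mol%), 4 Å MS, CH2Cl2; allylSnBu3, −20 °C, 72 h
Reagents that add atoms: allyltributylstannane, C=CC[Sn](CCCC)(CCCC)CCCC
Why: Keck asymmetric carbonyl allylation; the (S)-BINOL–titanium Lewis acid exposes one aldehyde face and sets the (R)-carbinol, which becomes C6 of the oxane after later inversion.

**Step 6**
Reactants: 7 (R)-1-Ar-hex-5-en-3-ol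
Product: 8 (R)-1-Ar-hex-5-en-3-yl acrylate
Conditions: acryloyl chloride, Et3N, DMAP (cat.), CH2Cl2, 0 °C
Reagents that add atoms: acryloyl chloride, C=CC(=O)Cl
Why: O-acylation of the secondary alcohol with retention installs the second alkene for ring closure.

**Step 7**
Reactants: 8 (R)-1-Ar-hex-5-en-3-yl acrylate
Product: 9 (R)-6-(2-Ar-ethyl)-5,6-dihydro-2H-pyran-2-one
Conditions: second-generation Grubbs catalyst RuCl2(=CHPh)(PCy3)(H2IMes) (5 mol%), CH2Cl2 (5 mM), 40 °C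
Reagents that add atoms: none
Why: Ring-closing metathesis of an acrylate with a terminal alkene gives the six-membered unsaturated lactone and leaves the stereocentre untouched.

**Step 8**
Reactants: 9 (R)-6-(2-Ar-ethyl)-5,6-dihydro-2H-pyran-2-one; 6 (E)-1-(2-iodoethenyl)-4-(triisopropylsilyloxy)benzene
Product: 12 (4R,6R)-4-[(E)-2-Ar-ethenyl]-6-(2-Ar-ethyl)oxan-2-one (4,6-trans), via vinyllithium 10 (not isolated), via divinylcuprate 11 (not isolated)
Conditions: 6 (2.2 equiv), t-BuLi (4.4 equiv), Et2O, −78 °C; CuI (1.1 equiv), THF, −40 °C; then 9, −78 → −30 °C; aq. NH4Cl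
Reagents that add atoms: none
Why: Conjugate (Michael-type) addition of a Gilman alkenylcuprate; axial attack anti to the pseudo-equatorial C6 side chain gives the 4,6-trans lactone, and iodine–lithium exchange keeps the E geometry.

**Step 9**
Reactants: 12 (4R,6R)-4-[(E)-2-Ar-ethenyl]-6-(2-Ar-ethyl)oxan-2-one; 5 4-(triisopropylsilyloxy)benzaldehyde
Product: 14 (3R,4S,6R)-3-[Ar(hydroxy)methyl]-4-[(E)-2-Ar-ethenyl]-6-(2-Ar-ethyl)oxan-2-one (3,4-trans; both carbinol epimers), via lithium enolate 13 (not isolated)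
Conditions: LiN(SiMe3)2 (1.1 equiv), THF, −78 °C; then 5, −78 °C; AcOH quench
Reagents that add atoms: none
Why: Key intermolecular aldol addition forming C2–C3; the aldehyde approaches the lactone enolate anti to the C4 styryl group and fixes C3 (3,4-trans), while the carbinol centre is left for steps 10 and 11.

**Step 10**
Reactants: 14 aldol adduct (both carbinol epimers)
Product: 15 (3R,4S,6R)-3-(4-triisopropylsilyloxybenzoyl)-4-[(E)-2-Ar-ethenyl]-6-(2-Ar-ethyl)oxan-2-one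
Conditions: Dess–Martin periodinane, NaHCO3, CH2Cl2, 0 °C → rt
Reagents that add atoms: none
Why: Dess–Martin oxidation merges both carbinol epimers into one β-keto lactone whose acidic C3 stays in (or equilibrates to) the favoured 3,4-trans arrangement.

**Step 11**
Reactants: 15 β-keto lactone
Product: 16 (3R,4S,6R)-3-[(R)-Ar(hydroxy)methyl]-4-[(E)-2-Ar-ethenyl]-6-(2-Ar-ethyl)oxan-2-one
Conditions: Zn(BH4)2, Et2O–CH2Cl2, −30 → 0 °C
Reagents that add atoms: none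
Why: Chelation-controlled ketone reduction; zinc ties ketone and lactone carbonyls into a six-membered chelate and hydride enters anti to C4, giving the syn (R)-carbinol that becomes C2.

**Step 12**
Reactants: 16 hydroxy lactone
Product: 17 (3R,4S,6R)-3-[(R)-Ar(triethylsilyloxy)methyl]-4-[(E)-2-Ar-ethenyl]-6-(2-Ar-ethyl)oxan-2-one
Conditions: Et3SiOTf, 2,6-lutidine, CH2Cl2, −78 °C
Reagents that add atoms: triethylsilyl triflate, CC[Si](CC)(CC)OS(=O)(=O)C(F)(F)F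
Why: Silylation masks the benzylic hydroxyl so that only the C6 hydroxyl is sulfonylated after ring opening.

**Step 13**
Reactants: 17 silylated lactone
Product: 18 (2R,3S,5R)-2-[(R)-Ar(triethylsilyloxy)methyl]-3-[(E)-2-Ar-ethenyl]-7-Ar-5-hydroxy-N-methoxy-N-methylheptanamide
Conditions: MeNHOMe·HCl, AlMe3, CH2Cl2, 0 °C → rt; aq. KNaC4H4O6
Reagents that add atoms: N,O-dimethylhydroxylamine hydrochloride, CNOC.Cl
Why: Weinreb aminolysis with the aluminium amide opens the lactone irreversibly, frees the C6 hydroxyl and stores the carboxyl carbon as a reducible amide without touching any stereocentre.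

**Step 14**
Reactants: 18 hydroxy Weinreb amide
Product: 19 (2R,3S,5R)-2-[(R)-Ar(triethylsilyloxy)methyl]-3-[(E)-2-Ar-ethenyl]-7-Ar-5-(methanesulfonyloxy)-N-methoxy-N-methylheptanamide
Conditions: MsCl, Et3N, CH2Cl2, −20 °C; used at once
Reagents that add atoms: methanesulfonyl chloride, CS(=O)(=O)Cl
Why: Sulfonylation on oxygen turns the (R)-C6 hydroxyl into a leaving group with retention.

**Step 15**
Reactants: 19 mesylate
Product: 20 (2R,3S,5R)-2-[(R)-Ar(hydroxy)methyl]-3-[(E)-2-Ar-ethenyl]-7-Ar-5-(methanesulfonyloxy)-N-methoxy-N-methylheptanamide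
Conditions: HF·pyridine, pyridine, THF, 0 °C
Reagents that add atoms: none
Why: Buffered HF cleaves the alkyl TES ether much faster than the aryl TIPS ethers and leaves the mesylate intact.

**Step 16**
Reactants: 20 hydroxy mesylate
Product: 21 (2R,3R,4S,6S)-2-Ar-4-[(E)-2-Ar-ethenyl]-6-(2-Ar-ethyl)-N-methoxy-N-methyloxane-3-carboxamide
Conditions: NaH, 15-crown-5 (cat.), THF, 0 °C → rt
Reagents that add atoms: none
Why: Intramolecular Williamson etherification (6-exo-tet SN2); the C2 alkoxide displaces the mesylate with inversion, turning (R)-C6 into (S) and giving the 2,6-trans, 4,6-cis oxane while C2, C3 and C4 keep their configuration.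

**Step 17**
Reactants: 21 oxane Weinreb amide
Product: 22 (2R,3R,4S,6S)-2-Ar-4-[(E)-2-Ar-ethenyl]-6-(2-Ar-ethyl)oxane-3-carbaldehyde
Conditions: i-Bu2AlH, THF, −78 °C; aq. KNaC4H4O6; used crude
Reagents that add atoms: none
Why: Weinreb amide reduction stops at the aldehyde through the chelated aluminium hemiaminal, and the cold neutral work-up avoids C3 epimerisation.

**Step 18**
Reactants: 3 3-Ar-propanal
Product: 23 (S)-1-Ar-hex-5-en-3-ol
Conditions: (R)-BINOL (10 mol%), Ti(OiPr)4 (10 mol%), 4 Å MS, CH2Cl2; allylSnBu3, −20 °C, 72 h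
Reagents that add atoms: allyltributylstannane, C=CC[Sn](CCCC)(CCCC)CCCC
Why: Keck asymmetric carbonyl allylation with the enantiomeric ligand sets the (S)-carbinol of the open-chain diarylheptanoid arm.

**Step 19**
Reactants: 23 (S)-1-Ar-hex-5-en-3-ol
Product: 24 (S)-tert-butyldimethyl[(1-Ar-hex-5-en-3-yl)oxy]silane
Conditions: t-BuMe2SiCl, imidazole, DMF, rt
Reagents that add atoms: tert-butyldimethylsilyl chloride, CC(C)(C)[Si](C)(C)Cl
Why: Silyl ether formation protects the carbinol through all later organometallic steps.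

**Step 20**
Reactants: 24 silyl ether
Product: 25 (S)-3-(tert-butyldimethylsilyloxy)-5-Ar-pentanal
Conditions: OsO4 (2 mol%), NaIO4 (4 equiv), 2,6-lutidine, dioxane–H2O, rt
Reagents that add atoms: osmium tetroxide, O=[Os](=O)(=O)=O, which delivers the new oxygen and is re-formed by sodium periodate, [Na+].[O-]I(=O)(=O)=O
Why: Lemieux–Johnson oxidative cleavage of the only alkene gives the β-silyloxy aldehyde without touching the electron-rich arene.

**Step 21**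
Reactants: 25 (S)-3-(tert-butyldimethylsilyloxy)-5-Ar-pentanal; 6 (E)-1-(2-iodoethenyl)-4-(triisopropylsilyloxy)benzene
Product: 27 (1E,5S)-5-(tert-butyldimethylsilyloxy)-1,7-di-Ar-hept-1-en-3-ol (both C3 epimers), via alkenylchromium dichloride 26 (not isolated)
Conditions: 6 (1.5 equiv), CrCl2 (4 equiv), NiCl2 (2 mol%), DMSO, rt; aq. NH4Cl
Reagents that add atoms: none
Why: Nozaki–Hiyama–Kishi coupling, in which NiCl2-catalysed metalation of the iodide gives the E-alkenylchromium dichloride (trivalent chromium) that adds 1,2 to the aldehyde under neutral conditions without β-elimination of the silyloxy group; the uncontrolled carbinol centre is erased in the next step.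

**Step 22**
Reactants: 27 allylic alcohols
Product: 28 (1E,5S)-5-(tert-butyldimethylsilyloxy)-1,7-di-Ar-hept-1-en-3-one
Conditions: Dess–Martin periodinane, NaHCO3, CH2Cl2, rt
Reagents that add atoms: none
Why: Dess–Martin oxidation of the allylic alcohol gives the enone without β-elimination of the silyloxy group.

**Step 23**
Reactants: 28 enone
Product: 29 (1E,3S,5S)-5-(tert-butyldimethylsilyloxy)-1,7-di-Ar-hept-1-en-3-ol (3,5-syn)
Conditions: (R)-2-methyl-CBS-oxazaborolidine (20 mol%), catecholborane, toluene, −78 °C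
Reagents that add atoms: none
Why: Corey–Bakshi–Shibata 1,2-reduction under reagent control (alkenyl as the large group) gives the (S)-allylic alcohol.

**Step 24**
Reactants: 29 (3S)-allylic alcohol
Product: 30 (1E,3S,5S)-5-(tert-butyldimethylsilyloxy)-1,7-di-Ar-hept-1-en-3-yl pyridine-2-carboxylate
Conditions: picolinic acid, DCC, DMAP (cat.), CH2Cl2, 0 °C → rt; used at once
Reagents that add atoms: picolinic acid, OC(=O)c1ccccn1
Why: Steglich esterification with retention installs the chelating picolinate leaving group.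

**Step 25**
Reactants: 31 5-methoxybenzene-1,3-diol
Product: 32 1-methoxy-3,5-bis(methoxymethoxy)benzene
Conditions: NaH, MeOCH2Cl, DMF, 0 °C → rt
Reagents that add atoms: chloromethyl methyl ether, COCCl
Why: Williamson-type O-alkylation gives the bis-MOM ether, whose two acetal groups direct the next metalation.

**Step 26**
Reactants: 32 1-methoxy-3,5-bis(methoxymethoxy)benzene; 30 allylic picolinate
Product: 36 2-[(1R,2E,5S)-5-(tert-butyldimethylsilyloxy)-1,7-di-Ar-hept-2-en-1-yl]-5-methoxy-1,3-bis(methoxymethoxy)benzene, via aryllithium 33 (not isolated), via aryl Grignard reagent 34 (not isolated), via diarylcuprate 35 (not isolated)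
Conditions: 32 (3 equiv), n-BuLi, THF, 0 °C; MgBr2·OEt2; CuBr·SMe2 (0.5 equiv per Mg), −40 °C; then 30, −40 → 0 °C; aq. NH4Cl
Reagents that add atoms: none
Why: Directed ortho-metalation between the two MOM ethers, then anti-SN2′ allylic substitution of the picolinate with 1,3-chirality transfer; the aryl enters the benzylic alkene carbon opposite the leaving group, setting the (R)-diarylmethine centre and the E-alkene.

**Step 27**
Reactants: 36 coupled arene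
Product: 37 2-bromo-4-[(1R,2E,5S)-5-(tert-butyldimethylsilyloxy)-1,7-di-Ar-hept-2-en-1-yl]-1-methoxy-3,5-bis(methoxymethoxy)benzene
Conditions: NBS (1.0 equiv), CH2Cl2, −40 → 0 °C, dark
Reagents that add atoms: N-bromosuccinimide, O=C1CCC(=O)N1Br
Why: Electrophilic aromatic bromination at one of the two equivalent free positions of the trioxygenated ring, which is far more reactive than the alkene or the silyloxyphenyl rings.

**Step 28**
Reactants: 37 aryl bromide; 22 oxane aldehyde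
Product: 39 secondary alcohol from addition of ring A to the aldehyde (both carbinol epimers; all other centres as in 37 and 22), via aryllithium 38 (not isolated)
Conditions: 37 (1.3 equiv), t-BuLi (2.6 equiv), Et2O, −78 °C, 10 min; then 22, −78 → −40 °C; aq. NH4Cl
Reagents that add atoms: none
Why: Bromine–lithium exchange outruns deprotonation of the diarylmethine C–H at −78 °C, and the chelated aryllithium adds 1,2 to the aldehyde; the new carbinol centre is removed in the next step.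

**Step 29**
Reactants: 39 secondary alcohol
Product: 40 fully protected ketone (ring A aryl ketone at oxane C3)
Conditions: Dess–Martin periodinane, NaHCO3, CH2Cl2, rt
Reagents that add atoms: none
Why: Dess–Martin oxidation of the benzylic alcohol gives the aryl ketone under buffered non-basic conditions that leave C3 unepimerised.

**Step 30**
Reactants: 40 protected ketone
Product: 41 ring A diol (both MOM groups removed; five aryl TIPS ethers and the TBS ether kept)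
Conditions: ZnBr2, n-PrSH, CH2Cl2, 0 °C, 15 min
Reagents that add atoms: none
Why: Lewis-acid/thiol acetal cleavage removes aryl MOM ethers within minutes while silyl ethers, alkenes and the benzylic oxane ether, still deactivated by its silyloxy aryl group, survive.

**Step 31**
Reactants: 41 ring A diol
Product: 42 blepharocalyxin B
Conditions: Bu4NF, AcOH (1:1), THF, 0 °C → rt
Reagents that add atoms: none
Why: Fluoride-mediated desilylation buffered with acetic acid removes the five aryl TIPS ethers and the TBS ether without base-induced retro-oxa-Michael opening or C3 epimerisation.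

## Compound list

1 | methyl 3-(4-hydroxyphenyl)propanoate | COC(=O)CCc1ccc(O)cc1 | starting material
2 | methyl 3-Ar-propanoate | COC(=O)CCc1ccc(O[Si](C(C)C)(C(C)C)C(C)C)cc1 | intermediate
3 | 3-Ar-propanal | O=CCCc1ccc(O[Si](C(C)C)(C(C)C)C(C)C)cc1 | intermediate
4 | 4-hydroxybenzaldehyde | O=Cc1ccc(O)cc1 | starting material
5 | 4-(triisopropylsilyloxy)benzaldehyde | O=Cc1ccc(O[Si](C(C)C)(C(C)C)C(C)C)cc1 | intermediate
6 | (E)-1-(2-iodoethenyl)-4-(triisopropylsilyloxy)benzene | I/C=C/c1ccc(O[Si](C(C)C)(C(C)C)C(C)C)cc1 | intermediate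
7 | (R)-1-Ar-hex-5-en-3-ol | C=CC[C@H](O)CCc1ccc(O[Si](C(C)C)(C(C)C)C(C)C)cc1 | intermediate
8 | (R)-1-Ar-hex-5-en-3-yl acrylate | C=CC[C@H](OC(=O)C=C)CCc1ccc(O[Si](C(C)C)(C(C)C)C(C)C)cc1 | intermediate
9 | (R)-6-(2-Ar-ethyl)-5,6-dihydro-2H-pyran-2-one | O=C1C=CC[C@@H](CCc2ccc(O[Si](C(C)C)(C(C)C)C(C)C)cc2)O1 | intermediate
10 | (E)-2-Ar-ethenyllithium | [Li]/C=C/c1ccc(O[Si](C(C)C)(C(C)C)C(C)C)cc1 | intermediate
11 | lithium bis[(E)-2-Ar-ethenyl]cuprate | [Li+].[Cu-](/C=C/c1ccc(O[Si](C(C)C)(C(C)C)C(C)C)cc1)/C=C/c1ccc(O[Si](C(C)C)(C(C)C)C(C)C)cc1 | intermediate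
12 | (4R,6R)-4-[(E)-2-Ar-ethenyl]-6-(2-Ar-ethyl)oxan-2-one | O=C1C[C@H](/C=C/c2ccc(O[Si](C(C)C)(C(C)C)C(C)C)cc2)C[C@@H](CCc2ccc(O[Si](C(C)C)(C(C)C)C(C)C)cc2)O1 | intermediate
13 | lithium enolate of 12 | [Li]OC1=C[C@H](/C=C/c2ccc(O[Si](C(C)C)(C(C)C)C(C)C)cc2)C[C@@H](CCc2ccc(O[Si](C(C)C)(C(C)C)C(C)C)cc2)O1 | intermediate
14 | (3R,4S,6R)-3-[Ar(hydroxy)methyl]-4-[(E)-2-Ar-ethenyl]-6-(2-Ar-ethyl)oxan-2-one, both carbinol epimers | O=C1[C@@H](C(O)c2ccc(O[Si](C(C)C)(C(C)C)C(C)C)cc2)[C@H](/C=C/c2ccc(O[Si](C(C)C)(C(C)C)C(C)C)cc2)C[C@@H](CCc2ccc(O[Si](C(C)C)(C(C)C)C(C)C)cc2)O1 | intermediate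
15 | (3R,4S,6R)-3-(4-triisopropylsilyloxybenzoyl)-4-[(E)-2-Ar-ethenyl]-6-(2-Ar-ethyl)oxan-2-one | O=C1[C@@H](C(=O)c2ccc(O[Si](C(C)C)(C(C)C)C(C)C)cc2)[C@H](/C=C/c2ccc(O[Si](C(C)C)(C(C)C)C(C)C)cc2)C[C@@H](CCc2ccc(O[Si](C(C)C)(C(C)C)C(C)C)cc2)O1 | intermediate
16 | (3R,4S,6R)-3-[(R)-Ar(hydroxy)methyl]-4-[(E)-2-Ar-ethenyl]-6-(2-Ar-ethyl)oxan-2-one | O=C1[C@@H]([C@@H](O)c2ccc(O[Si](C(C)C)(C(C)C)C(C)C)cc2)[C@H](/C=C/c2ccc(O[Si](C(C)C)(C(C)C)C(C)C)cc2)C[C@@H](CCc2ccc(O[Si](C(C)C)(C(C)C)C(C)C)cc2)O1 | intermediate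
17 | (3R,4S,6R)-3-[(R)-Ar(triethylsilyloxy)methyl]-4-[(E)-2-Ar-ethenyl]-6-(2-Ar-ethyl)oxan-2-one | O=C1[C@@H]([C@@H](O[Si](CC)(CC)CC)c2ccc(O[Si](C(C)C)(C(C)C)C(C)C)cc2)[C@H](/C=C/c2ccc(O[Si](C(C)C)(C(C)C)C(C)C)cc2)C[C@@H](CCc2ccc(O[Si](C(C)C)(C(C)C)C(C)C)cc2)O1 | intermediate
18 | (2R,3S,5R)-2-[(R)-Ar(triethylsilyloxy)methyl]-3-[(E)-2-Ar-ethenyl]-7-Ar-5-hydroxy-N-methoxy-N-methylheptanamide | CON(C)C(=O)[C@@H]([C@@H](O[Si](CC)(CC)CC)c1ccc(O[Si](C(C)C)(C(C)C)C(C)C)cc1)[C@H](/C=C/c1ccc(O[Si](C(C)C)(C(C)C)C(C)C)cc1)C[C@H](O)CCc1ccc(O[Si](C(C)C)(C(C)C)C(C)C)cc1 | intermediate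
19 | (2R,3S,5R)-2-[(R)-Ar(triethylsilyloxy)methyl]-3-[(E)-2-Ar-ethenyl]-7-Ar-5-(methanesulfonyloxy)-N-methoxy-N-methylheptanamide | CON(C)C(=O)[C@@H]([C@@H](O[Si](CC)(CC)CC)c1ccc(O[Si](C(C)C)(C(C)C)C(C)C)cc1)[C@H](/C=C/c1ccc(O[Si](C(C)C)(C(C)C)C(C)C)cc1)C[C@H](OS(C)(=O)=O)CCc1ccc(O[Si](C(C)C)(C(C)C)C(C)C)cc1 | intermediate
20 | (2R,3S,5R)-2-[(R)-Ar(hydroxy)methyl]-3-[(E)-2-Ar-ethenyl]-7-Ar-5-(methanesulfonyloxy)-N-methoxy-N-methylheptanamide | CON(C)C(=O)[C@@H]([C@@H](O)c1ccc(O[Si](C(C)C)(C(C)C)C(C)C)cc1)[C@H](/C=C/c1ccc(O[Si](C(C)C)(C(C)C)C(C)C)cc1)C[C@H](OS(C)(=O)=O)CCc1ccc(O[Si](C(C)C)(C(C)C)C(C)C)cc1 | intermediate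
21 | (2R,3R,4S,6S)-2-Ar-4-[(E)-2-Ar-ethenyl]-6-(2-Ar-ethyl)-N-methoxy-N-methyloxane-3-carboxamide | CON(C)C(=O)[C@@H]1[C@H](/C=C/c2ccc(O[Si](C(C)C)(C(C)C)C(C)C)cc2)C[C@H](CCc2ccc(O[Si](C(C)C)(C(C)C)C(C)C)cc2)O[C@H]1c1ccc(O[Si](C(C)C)(C(C)C)C(C)C)cc1 | intermediate
22 | (2R,3R,4S,6S)-2-Ar-4-[(E)-2-Ar-ethenyl]-6-(2-Ar-ethyl)oxane-3-carbaldehyde | O=C[C@@H]1[C@H](/C=C/c2ccc(O[Si](C(C)C)(C(C)C)C(C)C)cc2)C[C@H](CCc2ccc(O[Si](C(C)C)(C(C)C)C(C)C)cc2)O[C@H]1c1ccc(O[Si](C(C)C)(C(C)C)C(C)C)cc1 | intermediate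
23 | (S)-1-Ar-hex-5-en-3-ol | C=CC[C@@H](O)CCc1ccc(O[Si](C(C)C)(C(C)C)C(C)C)cc1 | intermediate
24 | (S)-tert-butyldimethyl[(1-Ar-hex-5-en-3-yl)oxy]silane | C=CC[C@@H](O[Si](C)(C)C(C)(C)C)CCc1ccc(O[Si](C(C)C)(C(C)C)C(C)C)cc1 | intermediate
25 | (S)-3-(tert-butyldimethylsilyloxy)-5-Ar-pentanal | O=CC[C@@H](O[Si](C)(C)C(C)(C)C)CCc1ccc(O[Si](C(C)C)(C(C)C)C(C)C)cc1 | intermediate
26 | (E)-2-Ar-ethenylchromium dichloride | Cl[Cr](Cl)/C=C/c1ccc(O[Si](C(C)C)(C(C)C)C(C)C)cc1 | intermediate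
27 | (1E,5S)-5-(tert-butyldimethylsilyloxy)-1,7-di-Ar-hept-1-en-3-ol, both C3 epimers | OC(/C=C/c1ccc(O[Si](C(C)C)(C(C)C)C(C)C)cc1)C[C@@H](O[Si](C)(C)C(C)(C)C)CCc1ccc(O[Si](C(C)C)(C(C)C)C(C)C)cc1 | intermediate
28 | (1E,5S)-5-(tert-butyldimethylsilyloxy)-1,7-di-Ar-hept-1-en-3-one | O=C(/C=C/c1ccc(O[Si](C(C)C)(C(C)C)C(C)C)cc1)C[C@@H](O[Si](C)(C)C(C)(C)C)CCc1ccc(O[Si](C(C)C)(C(C)C)C(C)C)cc1 | intermediate
29 | (1E,3S,5S)-5-(tert-butyldimethylsilyloxy)-1,7-di-Ar-hept-1-en-3-ol | O[C@H](/C=C/c1ccc(O[Si](C(C)C)(C(C)C)C(C)C)cc1)C[C@@H](O[Si](C)(C)C(C)(C)C)CCc1ccc(O[Si](C(C)C)(C(C)C)C(C)C)cc1 | intermediate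
30 | (1E,3S,5S)-5-(tert-butyldimethylsilyloxy)-1,7-di-Ar-hept-1-en-3-yl pyridine-2-carboxylate | O=C(O[C@H](/C=C/c1ccc(O[Si](C(C)C)(C(C)C)C(C)C)cc1)C[C@@H](O[Si](C)(C)C(C)(C)C)CCc1ccc(O[Si](C(C)C)(C(C)C)C(C)C)cc1)c1ccccn1 | intermediate
31 | 5-methoxybenzene-1,3-diol | COc1cc(O)cc(O)c1 | starting material
32 | 1-methoxy-3,5-bis(methoxymethoxy)benzene | COCOc1cc(OC)cc(OCOC)c1 | intermediate
33 | 4-methoxy-2,6-bis(methoxymethoxy)phenyllithium | [Li]c1c(OCOC)cc(OC)cc1OCOC | intermediate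
34 | 4-methoxy-2,6-bis(methoxymethoxy)phenylmagnesium bromide | Br[Mg]c1c(OCOC)cc(OC)cc1OCOC | intermediate
35 | bromomagnesium bis[4-methoxy-2,6-bis(methoxymethoxy)phenyl]cuprate | Br[Mg+].COCOc1cc(OC)cc(OCOC)c1[Cu-]c1c(OCOC)cc(OC)cc1OCOC | intermediate
36 | 2-[(1R,2E,5S)-5-(tert-butyldimethylsilyloxy)-1,7-di-Ar-hept-2-en-1-yl]-5-methoxy-1,3-bis(methoxymethoxy)benzene | COc1cc(OCOC)c([C@H](/C=C/C[C@@H](O[Si](C)(C)C(C)(C)C)CCc2ccc(O[Si](C(C)C)(C(C)C)C(C)C)cc2)c2ccc(O[Si](C(C)C)(C(C)C)C(C)C)cc2)c(OCOC)c1 | intermediate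
37 | 2-bromo-4-[(1R,2E,5S)-5-(tert-butyldimethylsilyloxy)-1,7-di-Ar-hept-2-en-1-yl]-1-methoxy-3,5-bis(methoxymethoxy)benzene | COc1cc(OCOC)c([C@H](/C=C/C[C@@H](O[Si](C)(C)C(C)(C)C)CCc2ccc(O[Si](C(C)C)(C(C)C)C(C)C)cc2)c2ccc(O[Si](C(C)C)(C(C)C)C(C)C)cc2)c(OCOC)c1Br | intermediate
38 | aryllithium from 37 (Li in place of Br) | COc1cc(OCOC)c([C@H](/C=C/C[C@@H](O[Si](C)(C)C(C)(C)C)CCc2ccc(O[Si](C(C)C)(C(C)C)C(C)C)cc2)c2ccc(O[Si](C(C)C)(C(C)C)C(C)C)cc2)c(OCOC)c1[Li] | intermediate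
39 | secondary alcohol joining ring A of 37 to the formyl carbon of 22, both carbinol epimers | COc1cc(OCOC)c([C@H](/C=C/C[C@@H](O[Si](C)(C)C(C)(C)C)CCc2ccc(O[Si](C(C)C)(C(C)C)C(C)C)cc2)c2ccc(O[Si](C(C)C)(C(C)C)C(C)C)cc2)c(OCOC)c1C(O)[C@@H]1[C@H](/C=C/c2ccc(O[Si](C(C)C)(C(C)C)C(C)C)cc2)C[C@H](CCc2ccc(O[Si](C(C)C)(C(C)C)C(C)C)cc2)O[C@H]1c1ccc(O[Si](C(C)C)(C(C)C)C(C)C)cc1 | intermediate
40 | fully protected blepharocalyxin B (five aryl TIPS ethers, TBS ether, two MOM ethers) | COc1cc(OCOC)c([C@H](/C=C/C[C@@H](O[Si](C)(C)C(C)(C)C)CCc2ccc(O[Si](C(C)C)(C(C)C)C(C)C)cc2)c2ccc(O[Si](C(C)C)(C(C)C)C(C)C)cc2)c(OCOC)c1C(=O)[C@@H]1[C@H](/C=C/c2ccc(O[Si](C(C)C)(C(C)C)C(C)C)cc2)C[C@H](CCc2ccc(O[Si](C(C)C)(C(C)C)C(C)C)cc2)O[C@H]1c1ccc(O[Si](C(C)C)(C(C)C)C(C)C)cc1 | intermediate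
41 | ring A diol (five aryl TIPS ethers and TBS ether kept) | COc1cc(O)c([C@H](/C=C/C[C@@H](O[Si](C)(C)C(C)(C)C)CCc2ccc(O[Si](C(C)C)(C(C)C)C(C)C)cc2)c2ccc(O[Si](C(C)C)(C(C)C)C(C)C)cc2)c(O)c1C(=O)[C@@H]1[C@H](/C=C/c2ccc(O[Si](C(C)C)(C(C)C)C(C)C)cc2)C[C@H](CCc2ccc(O[Si](C(C)C)(C(C)C)C(C)C)cc2)O[C@H]1c1ccc(O[Si](C(C)C)(C(C)C)C(C)C)cc1 | intermediate
42 | blepharocalyxin B | COc1cc(O)c([C@H](/C=C/C[C@@H](O)CCc2ccc(O)cc2)c2ccc(O)cc2)c(O)c1C(=O)[C@@H]1[C@H](/C=C/c2ccc(O)cc2)C[C@H](CCc2ccc(O)cc2)O[C@H]1c1ccc(O)cc1 | target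

## Step count and risks

Total: 31 steps. Longest linear sequence: 19 steps (1, 2, 5–17, 28–31).

**Risk 1, step 16 (oxane closure).** The secondary mesylate may eliminate or be captured by the amide carbonyl oxygen before the hindered benzylic alkoxide attacks. The fallback sets out from 18: removal of the TES group with HF·pyridine gives (2R,3S,5R)-2-[(R)-Ar(hydroxy)methyl]-3-[(E)-2-Ar-ethenyl]-7-Ar-5-hydroxy-N-methoxy-N-methylheptanamide F1. The ring is then closed by Mitsunobu cyclodehydration (PPh3, diisopropyl azodicarboxylate, toluene, 0 °C → rt): the less hindered C6 hydroxyl is activated as the oxyphosphonium ion and displaced with inversion by the benzylic hydroxyl, with no sulfonate or strong base. The route is rejoined at 21.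

**Risk 2, step 26 (anti-SN2′ arylation).** The di-ortho-substituted arylcopper may transfer sluggishly or attack the α-carbon. The fallback reverses the roles, so that the hindered ring sits on the electrophile and an unhindered arylcopper does the substitution; it sets out from 32 and 25. Aryllithium 33 is quenched with DMF to give 4-methoxy-2,6-bis(methoxymethoxy)benzaldehyde F2, and Takai olefination (CrCl2, CHI3) gives (E)-2-(2-iodoethenyl)-5-methoxy-1,3-bis(methoxymethoxy)benzene F3. t-BuLi converts F3 into (E)-2-[4-methoxy-2,6-bis(methoxymethoxy)phenyl]ethenyllithium F4, which adds to 25 to give the (1E,5S)-hept-1-en-3-ol epimers F5. Dess–Martin oxidation gives enone F6, and (S)-2-methyl-CBS-oxazaborolidine with catecholborane gives the (1E,3R,5S)-allylic alcohol F7 (3,5-anti). Picolinic acid/DCC gives picolinate F8. 4-(Triisopropylsilyloxy)phenylmagnesium bromide F9 (from commercial (4-bromophenoxy)triisopropylsilane and Mg) with CuBr·SMe2 forms bromomagnesium bis[4-(triisopropylsilyloxy)phenyl]cuprate F10, which attacks F8 anti-SN2′. Because the aryl priorities at the new centre are exchanged, the (3R)-picolinate gives the same (R)-diarylmethine. The route is rejoined at 36.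

**Risk 3, step 28 (aryllithium addition to the hindered, enolisable aldehyde).** Enolisation of 22 or proton transfer from the diarylmethine C–H can compete. The fallback sets out from 22 and 37 and uses a non-basic acyl coupling. Pinnick oxidation (NaClO2, NaH2PO4, 2-methyl-2-butene) of 22 gives (2R,3R,4S,6S)-2-Ar-4-[(E)-2-Ar-ethenyl]-6-(2-Ar-ethyl)oxane-3-carboxylic acid F11, and EtSH, DCC and DMAP give the S-ethyl thioester F12. Bromide 37 is converted via 38 with ZnCl2 into the arylzinc chloride F13. Fukuyama coupling of F12 with F13 (PdCl2(PPh3)2, toluene–THF, rt) gives the ketone directly. The route is rejoined at 40, bypassing 39 and step 29.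

## Further compounds

F1 | step 16 | (2R,3S,5R)-2-[(R)-Ar(hydroxy)methyl]-3-[(E)-2-Ar-ethenyl]-7-Ar-5-hydroxy-N-methoxy-N-methylheptanamide | CON(C)C(=O)[C@@H]([C@@H](O)c1ccc(O[Si](C(C)C)(C(C)C)C(C)C)cc1)[C@H](/C=C/c1ccc(O[Si](C(C)C)(C(C)C)C(C)C)cc1)C[C@H](O)CCc1ccc(O[Si](C(C)C)(C(C)C)C(C)C)cc1
F2 | step 26 | 4-methoxy-2,6-bis(methoxymethoxy)benzaldehyde | COCOc1cc(OC)cc(OCOC)c1C=O
F3 | step 26 | (E)-2-(2-iodoethenyl)-5-methoxy-1,3-bis(methoxymethoxy)benzene | COCOc1cc(OC)cc(OCOC)c1/C=C/I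
F4 | step 26 | (E)-2-[4-methoxy-2,6-bis(methoxymethoxy)phenyl]ethenyllithium | COCOc1cc(OC)cc(OCOC)c1/C=C/[Li]
F5 | step 26 | (1E,5S)-5-(tert-butyldimethylsilyloxy)-1-[4-methoxy-2,6-bis(methoxymethoxy)phenyl]-7-Ar-hept-1-en-3-ol, both C3 epimers | COCOc1cc(OC)cc(OCOC)c1/C=C/C(O)C[C@@H](O[Si](C)(C)C(C)(C)C)CCc1ccc(O[Si](C(C)C)(C(C)C)C(C)C)cc1
F6 | step 26 | (1E,5S)-5-(tert-butyldimethylsilyloxy)-1-[4-methoxy-2,6-bis(methoxymethoxy)phenyl]-7-Ar-hept-1-en-3-one | COCOc1cc(OC)cc(OCOC)c1/C=C/C(=O)C[C@@H](O[Si](C)(C)C(C)(C)C)CCc1ccc(O[Si](C(C)C)(C(C)C)C(C)C)cc1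
F7 | step 26 | (1E,3R,5S)-5-(tert-butyldimethylsilyloxy)-1-[4-methoxy-2,6-bis(methoxymethoxy)phenyl]-7-Ar-hept-1-en-3-ol | O[C@@H](/C=C/c1c(OCOC)cc(OC)cc1OCOC)C[C@@H](O[Si](C)(C)C(C)(C)C)CCc1ccc(O[Si](C(C)C)(C(C)C)C(C)C)cc1
F8 | step 26 | (1E,3R,5S)-5-(tert-butyldimethylsilyloxy)-1-[4-methoxy-2,6-bis(methoxymethoxy)phenyl]-7-Ar-hept-1-en-3-yl pyridine-2-carboxylate | O=C(O[C@@H](/C=C/c1c(OCOC)cc(OC)cc1OCOC)C[C@@H](O[Si](C)(C)C(C)(C)C)CCc1ccc(O[Si](C(C)C)(C(C)C)C(C)C)cc1)c1ccccn1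
F9 | step 26 | 4-(triisopropylsilyloxy)phenylmagnesium bromide | Br[Mg]c1ccc(O[Si](C(C)C)(C(C)C)C(C)C)cc1
F10 | step 26 | bromomagnesium bis[4-(triisopropylsilyloxy)phenyl]cuprate | Br[Mg+].CC(C)[Si](Oc1ccc([Cu-]c2ccc(O[Si](C(C)C)(C(C)C)C(C)C)cc2)cc1)(C(C)C)C(C)C
F11 | step 28 | (2R,3R,4S,6S)-2-Ar-4-[(E)-2-Ar-ethenyl]-6-(2-Ar-ethyl)oxane-3-carboxylic acid | OC(=O)[C@@H]1[C@H](/C=C/c2ccc(O[Si](C(C)C)(C(C)C)C(C)C)cc2)C[C@H](CCc2ccc(O[Si](C(C)C)(C(C)C)C(C)C)cc2)O[C@H]1c1ccc(O[Si](C(C)C)(C(C)C)C(C)C)cc1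
F12 | step 28 | S-ethyl (2R,3R,4S,6S)-2-Ar-4-[(E)-2-Ar-ethenyl]-6-(2-Ar-ethyl)oxane-3-carbothioate | CCSC(=O)[C@@H]1[C@H](/C=C/c2ccc(O[Si](C(C)C)(C(C)C)C(C)C)cc2)C[C@H](CCc2ccc(O[Si](C(C)C)(C(C)C)C(C)C)cc2)O[C@H]1c1ccc(O[Si](C(C)C)(C(C)C)C(C)C)cc1
F13 | step 28 | arylzinc chloride from 37 (ZnCl in place of Br) | COc1cc(OCOC)c([C@H](/C=C/C[C@@H](O[Si](C)(C)C(C)(C)C)CCc2ccc(O[Si](C(C)C)(C(C)C)C(C)C)cc2)c2ccc(O[Si](C(C)C)(C(C)C)C(C)C)cc2)c(OCOC)c1[Zn]Cl
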